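The diaryl ketone is cut on both sides of its carbonyl carbon, which bridges two crowded positions: C1' of ring A, whose neighbours C2' and C6' both carry oxygen, and C5 of ring B, peri to the vinylic C4 of the pyran ring. Because this carbon bears nothing but oxygen, carbon monoxide can deliver it. One palladium-catalysed carbonylative Suzuki–Miyaura coupling therefore joins a chromenyl C5 triflate, CO and 2,4,6-trimethoxyphenylboronic acid, making the C5–C(=O) and C(=O)–C1' bonds together. The precursor is the 2,2-dimethyl-2H-chromene with OTf at C5 and OTIPS at C7; silylating phloroglucinol before the chromene annulation lets the bulky silyl ether steer ring formation.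

Key step: step 4

Assumption: the target has no stereocentre and its only alkene (C3=C4) is endocyclic, so no stereocontrol is needed. Chromene numbering O1 to C8a is used; ring A is the dimethoxyphenol ring and ring B is the benzo ring of the chromene.

Step 1
Reactants: 1 phloroglucinol
Product: 2 5-(triisopropylsilyloxy)benzene-1,3-diol
Conditions: TIPSCl (1 equiv), imidazole (1.5 equiv), 1 (3 equiv), DMF, 0 °C to rt
Reagents that add atoms: triisopropylsilyl chloride, CC(C)[Si](Cl)(C(C)C)C(C)C
Why: Imidazole-mediated O-silylation (silyl ether formation) of a threefold-symmetric triol poses no regiochemical question, and an excess of cheap, water-soluble 1, removed by aqueous washing, should hold the reaction at the monoether.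

Step 2
Reactants: 2 5-(triisopropylsilyloxy)benzene-1,3-diol; 3 3-methylbut-2-enal
Product: 5 2,2-dimethyl-7-(triisopropylsilyloxy)-2H-chromen-5-ol, via ortho-quinone methide 4 (not isolated)
Conditions: 3 (1.3 equiv), ethylenediammonium diacetate (10 mol %), toluene, reflux
Reagents that add atoms: none
Why: A Knoevenagel-type condensation at the ring carbon between the two free hydroxyls, the only nucleophilic site not shielded by OTIPS, should give 4, whose oxa-6π electrocyclisation closes the pyran (formal [3+3] chromene annulation), and the same shielding of C6 in 5 should suppress a second annulation.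

Step 3
Reactants: 5 2,2-dimethyl-7-(triisopropylsilyloxy)-2H-chromen-5-ol
Product: 6 2,2-dimethyl-7-(triisopropylsilyloxy)-2H-chromen-5-yl trifluoromethanesulfonate
Conditions: Tf2O (1.2 equiv), pyridine (3 equiv), CH2Cl2, −20 to 0 °C
Reagents that add atoms: trifluoromethanesulfonic anhydride, O=S(=O)(OS(=O)(=O)C(F)(F)F)C(F)(F)F
Why: O-Sulfonylation of the single free phenol runs in a basic medium at low temperature, which should spare both the acid-sensitive chromene and the aryl silyl ether.

Step 4
Reactants: 6 2,2-dimethyl-7-(triisopropylsilyloxy)-2H-chromen-5-yl trifluoromethanesulfonate; 7 carbon monoxide; 8 2,4,6-trimethoxyphenylboronic acid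
Product: 9 [2,2-dimethyl-7-(triisopropylsilyloxy)-2H-chromen-5-yl](2,4,6-trimethoxyphenyl)methanone
Conditions: PdCl2(dppf) (5 mol %; dppf = 1,1'-bis(diphenylphosphino)ferrocene), KI (3 equiv), K2CO3 (3 equiv), CO (1 atm), anisole, 80 °C; 8 (2 equiv) added in portions
Reagents that add atoms: none
Why: Zerovalent palladium, formed in situ from PdCl2(dppf), adds oxidatively to the C5–OTf bond of 6, iodide displaces triflate from the divalent arylpalladium species, CO inserts to give the aroyl complex, carbonate-activated 8 transmetalates, and reductive elimination releases 9 with both new bonds, C5–C(=O) and C(=O)–C1', in place. The closest known reaction type is the carbonylative Suzuki–Miyaura coupling of aryl triflates with arylboronic acids, applied here to a new pair of partners. No ring is closed and no stereocentre is created. The selectivity required is ketone over direct biaryl formation, and the substrates secure it: the two ortho methoxy groups of 8 retard transmetalation, while the ortho vinyl substituent at C4a favours migratory insertion of CO into the crowded aryl–palladium bond, so insertion should come first. The main competitor, base-induced protodeboronation of the electron-rich 8, is countered by the water-poor K2CO3/anisole medium and portionwise addition of an excess. The C3=C4 alkene cannot trap the aroylpalladium species because that would need a strained five-membered endo closure across the peri positions, and the aryl TIPS ether should tolerate anhydrous carbonate.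

Step 5
Reactants: 9 [2,2-dimethyl-7-(triisopropylsilyloxy)-2H-chromen-5-yl](2,4,6-trimethoxyphenyl)methanone
Product: 11 [2,2-dimethyl-7-(triisopropylsilyloxy)-2H-chromen-5-yl](2-hydroxy-4,6-dimethoxyphenyl)methanone, via dichloroboron chelate 10 (not isolated)
Conditions: BCl3 (1.2 equiv), CH2Cl2, −78 to −20 °C; then cold aq. NaHCO3
Reagents that add atoms: none
Why: In this chelation-directed Lewis-acid ether cleavage BCl3 binds the ketone oxygen and one of the two equivalent ortho methoxy oxygens, chloride removes that methyl group, and the six-membered chelate 10 then occupies the carbonyl, so the other ortho and the para methoxy groups, the silyl ether and, at low temperature with a buffered quench, the chromene should stay intact.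

Step 6
Reactants: 11 [2,2-dimethyl-7-(triisopropylsilyloxy)-2H-chromen-5-yl](2-hydroxy-4,6-dimethoxyphenyl)methanone
Product: 12 (2-hydroxy-4,6-dimethoxyphenyl)(7-hydroxy-2,2-dimethyl-2H-chromen-5-yl)methanone (target)
Conditions: TBAF (1.1 equiv), AcOH (1.1 equiv), THF, 0 °C
Reagents that add atoms: none
Why: Fluoride-induced desilylation of the aryl silyl ether is driven by Si–F bond formation, and the acetic acid buffer keeps the medium near neutral so that the hydrogen-bonded hydroxy ketone and the chromene should be unaffected.

Compound list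
1 | phloroglucinol (benzene-1,3,5-triol) | Oc1cc(O)cc(O)c1 | starting material
2 | 5-(triisopropylsilyloxy)benzene-1,3-diol | CC(C)[Si](Oc1cc(O)cc(O)c1)(C(C)C)C(C)C | intermediate
3 | 3-methylbut-2-enal | CC(C)=CC=O | starting material
4 | (6Z)-5-hydroxy-6-(3-methylbut-2-en-1-ylidene)-3-(triisopropylsilyloxy)cyclohexa-2,4-dien-1-one (ortho-quinone methide, not isolated) | CC(C)=C/C=C1\C(=O)C=C(O[Si](C(C)C)(C(C)C)C(C)C)C=C1O | intermediate
5 | 2,2-dimethyl-7-(triisopropylsilyloxy)-2H-chromen-5-ol | CC1(C)C=Cc2c(O)cc(O[Si](C(C)C)(C(C)C)C(C)C)cc2O1 | intermediate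
6 | 2,2-dimethyl-7-(triisopropylsilyloxy)-2H-chromen-5-yl trifluoromethanesulfonate | CC1(C)C=Cc2c(OS(=O)(=O)C(F)(F)F)cc(O[Si](C(C)C)(C(C)C)C(C)C)cc2O1 | intermediate
7 | carbon monoxide | [C-]#[O+] | starting material
8 | 2,4,6-trimethoxyphenylboronic acid | COc1cc(OC)c(B(O)O)c(OC)c1 | starting material
9 | [2,2-dimethyl-7-(triisopropylsilyloxy)-2H-chromen-5-yl](2,4,6-trimethoxyphenyl)methanone | COc1cc(OC)c(C(=O)c2cc(O[Si](C(C)C)(C(C)C)C(C)C)cc3c2C=CC(C)(C)O3)c(OC)c1 | intermediate
10 | dichloro(aryloxy)borane of 11, carbonyl-chelated, drawn without the O to B dative bond (not isolated) | COc1cc(OC)c(C(=O)c2cc(O[Si](C(C)C)(C(C)C)C(C)C)cc3c2C=CC(C)(C)O3)c(OB(Cl)Cl)c1 | intermediate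
11 | [2,2-dimethyl-7-(triisopropylsilyloxy)-2H-chromen-5-yl](2-hydroxy-4,6-dimethoxyphenyl)methanone | COc1cc(O)c(C(=O)c2cc(O[Si](C(C)C)(C(C)C)C(C)C)cc3c2C=CC(C)(C)O3)c(OC)c1 | intermediate
12 | (2-hydroxy-4,6-dimethoxyphenyl)(7-hydroxy-2,2-dimethyl-2H-chromen-5-yl)methanone | COc1cc(O)c(C(=O)c2cc(O)cc3c2C=CC(C)(C)O3)c(OC)c1 | target

Total step count: 6
Longest linear sequence: 6 steps (1 to 12)

Steps most likely to fail

**1. Step 4.** Transmetalation of the doubly ortho-substituted, electron-rich boronic acid may be slow. Protodeboronation, base-induced S–O cleavage of the triflate, or capture of the aroylpalladium species by traces of water could then overtake ketone formation.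

The fallback sets out from 6 and comes back at 9. It installs the carbonyl carbon first and brings in ring A as a carbanion.
- Reductive carbonylation of 6 (Pd(OAc)2, dppp, CO 1 atm, Et3SiH, Et3N, DMF, 70 °C) should give 2,2-dimethyl-7-(triisopropylsilyloxy)-2H-chromene-5-carbaldehyde F1.
- Lithiation of commercial 1,3,5-trimethoxybenzene (n-BuLi, THF, 0 °C) should give 2,4,6-trimethoxyphenyllithium F2.
- F2 adds to F1 at −78 °C (aq. NH4Cl quench) to give racemic [2,2-dimethyl-7-(triisopropylsilyloxy)-2H-chromen-5-yl](2,4,6-trimethoxyphenyl)methanol F3.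
- Oxidation of this doubly benzylic alcohol with MnO2 in CH2Cl2 should return 9.

**2. Step 2.** The enal may bond in part at a ring carbon next to the silyl ether, giving the wrong chromene regiochemistry. The condensation may also lag behind self-condensation of the enal.

The fallback sets out from 1 and comes back at 6. It replaces steric control by hydrogen-bond control.
- Friedel–Crafts acylation and oxa-Michael closure of 1 with 3-methylbut-2-enoic acid in P2O5/MeSO3H (70 °C) should give 5,7-dihydroxy-2,2-dimethylchroman-4-one F4. Its acyl group deactivates the ring against further reaction.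
- The C5 hydroxyl is tied to the C4 ketone by a hydrogen bond, so TIPSCl/imidazole should take only the C7 hydroxyl and give 5-hydroxy-2,2-dimethyl-7-(triisopropylsilyloxy)chroman-4-one F5.
- Tf2O/pyridine should give 2,2-dimethyl-4-oxo-7-(triisopropylsilyloxy)chroman-5-yl trifluoromethanesulfonate F6.
- NaBH4 (THF–MeOH, 0 °C) should give racemic 4-hydroxy-2,2-dimethyl-7-(triisopropylsilyloxy)chroman-5-yl trifluoromethanesulfonate F7.
- Dehydration with catalytic p-TsOH in warm toluene, assisted by the para silyloxy and ortho ring oxygen donors, should deliver 6.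

**3. Step 5.** The Lewis acid may ionise the allylic C2–O1 bond of the chromene, HCl may add across C3=C4 during the quench, or a second methyl ether may be lost.

The fallback sets out from 6 and comes back at 11. It avoids ether cleavage altogether by carrying the future C2' hydroxyl as an acetal.
- Commercial 3,5-dimethoxyphenol with MOMCl/iPr2NEt should give 1,3-dimethoxy-5-(methoxymethoxy)benzene F8.
- Directed ortho-lithiation (n-BuLi, THF, 0 °C) between the OMOM and OMe groups should give 2,4-dimethoxy-6-(methoxymethoxy)phenyllithium F9.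
- Trapping with iPrOBpin (aq. NH4Cl quench) should give 2-[2,4-dimethoxy-6-(methoxymethoxy)phenyl]-4,4,5,5-tetramethyl-1,3,2-dioxaborolane F10.
- Coupling of F10 with 6 and 7 under the conditions of step 4 should give [2,4-dimethoxy-6-(methoxymethoxy)phenyl][2,2-dimethyl-7-(triisopropylsilyloxy)-2H-chromen-5-yl]methanone F11.
- Catalytic p-TsOH in MeOH at rt to 40 °C should remove the acetal and give 11.

Further compounds
F1 | step 4 | 2,2-dimethyl-7-(triisopropylsilyloxy)-2H-chromene-5-carbaldehyde | CC1(C)C=Cc2c(C=O)cc(O[Si](C(C)C)(C(C)C)C(C)C)cc2O1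
F2 | step 4 | 2,4,6-trimethoxyphenyllithium | [Li]c1c(OC)cc(OC)cc1OC
F3 | step 4 | [2,2-dimethyl-7-(triisopropylsilyloxy)-2H-chromen-5-yl](2,4,6-trimethoxyphenyl)methanol (racemic) | COc1cc(OC)c(C(O)c2cc(O[Si](C(C)C)(C(C)C)C(C)C)cc3c2C=CC(C)(C)O3)c(OC)c1
F4 | step 2 | 5,7-dihydroxy-2,2-dimethylchroman-4-one | CC1(C)CC(=O)c2c(O)cc(O)cc2O1
F5 | step 2 | 5-hydroxy-2,2-dimethyl-7-(triisopropylsilyloxy)chroman-4-one | CC1(C)CC(=O)c2c(O)cc(O[Si](C(C)C)(C(C)C)C(C)C)cc2O1
F6 | step 2 | 2,2-dimethyl-4-oxo-7-(triisopropylsilyloxy)chroman-5-yl trifluoromethanesulfonate | CC1(C)CC(=O)c2c(OS(=O)(=O)C(F)(F)F)cc(O[Si](C(C)C)(C(C)C)C(C)C)cc2O1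
F7 | step 2 | 4-hydroxy-2,2-dimethyl-7-(triisopropylsilyloxy)chroman-5-yl trifluoromethanesulfonate (racemic) | CC1(C)CC(O)c2c(OS(=O)(=O)C(F)(F)F)cc(O[Si](C(C)C)(C(C)C)C(C)C)cc2O1
F8 | step 5 | 1,3-dimethoxy-5-(methoxymethoxy)benzene | COCOc1cc(OC)cc(OC)c1
F9 | step 5 | 2,4-dimethoxy-6-(methoxymethoxy)phenyllithium | COCOc1cc(OC)cc(OC)c1[Li]
F10 | step 5 | 2-[2,4-dimethoxy-6-(methoxymethoxy)phenyl]-4,4,5,5-tetramethyl-1,3,2-dioxaborolane | COCOc1cc(OC)cc(OC)c1B1OC(C)(C)C(C)(C)O1
F11 | step 5 | [2,4-dimethoxy-6-(methoxymethoxy)phenyl][2,2-dimethyl-7-(triisopropylsilyloxy)-2H-chromen-5-yl]methanone | COCOc1cc(OC)cc(OC)c1C(=O)c1cc(O[Si](C(C)C)(C(C)C)C(C)C)cc2c1C=CC(C)(C)O2
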